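## The problem

CNP0500052.1 (**29**) is an elemane-type sesquiterpene lactone: one cyclohexane (C5–C10) in which every ring carbon is a stereocentre, cis-fused at C7–C8 to an α-methylene-γ-butyrolactone (C11, C12, methylene C13, ring oxygen on C8). The numbering used throughout is: C5 carries the 3-acetoxyprop-1-en-2-yl group (C4, methylene C3, acetoxymethyl C15), C6 the isobutyrate, C7 the lactone carbon C11, C8 the lactone oxygen, C9 the acetate, and C10 the methyl group C14 and the vinyl group C1=C2. β is the ring face that carries C14, α the other face. The substituents on C5, C6, C7 and C8 are all β, while the C9 acetate and the C10 vinyl group are α, so four contiguous cis substituents stand next to a trans-diol unit and a quaternary carbon. The vicinal pair C5/C10 (alkenyl groups trans) cannot be corrected later and must come from reagent control. After that C9 can be set from C10/C5, C7 from C9, C8 and C9 from the C7 side chain, and C6 last from the ring as a whole. The molecule is fragile: the methylene lactone is a Michael acceptor; the esters are of two kinds and exclude enolate chemistry once they are present; a C6 ketone has the lactone oxygen in the β-position and enolisable C5 and C7; and the two alkenyl groups form a 1,5-diene. The enabling feature is that C5 and C10 are adjacent, carry the two alkenyl groups and lie between the oxygenated carbons C6 and C9. They are therefore the β- and α-carbons of a 2-methylcyclohex-2-enone whose carbonyl is C9 and whose γ-carbon C6 is a ketal carbon.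

## Retrosynthesis

**C6 ester and carbinol.** The C6–O acyl bond of **29** is cut first, giving alcohol **28**, which comes from ketone **27** by hydride addition to the α face. Selective esterification of a triol was rejected. Instead C6 stays masked as the dimethyl ketal of **26** while the C9 and C15 hydroxyls of **25** are acetylated together, so the ketal is what distinguishes the isobutyrate site. The forward reduction must avoid the β face, which carries the C5 and C7 substituents, C14 and the lactone oxygen.

**Methylene group.** C11=C13 is traced to the saturated lactone **20** and the iminium salt **21** (Mannich base **22**, ammonium salt **23**, elimination to **24**). This is placed before any acylation, because a lactone enolate cannot be formed beside acetates, and before the ketal is removed, so that C11 is the only enolisable carbon.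

**Lactone C–O bond and C9 oxygen.** The C8–O bond and the C9 hydroxyl of **20** are traced to the α-epoxide **19** of the γ,δ-unsaturated acid **18**. The carboxyl group, held on the β face by C7, opens the epoxide at C8 with inversion, so one operation gives the cis ring fusion and the trans C8/C9 relationship. The neighbouring cuts set C9 wrongly: a halolactonisation would leave a C9 halide that could only be exchanged with inversion at a neopentyl centre, and reduction of a C9 ketone in the finished lactone would place the hydroxyl cis to the C8 oxygen. The forward step must select the ring alkene among three alkenes and its α face.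

**C7–C11 bond.** Acid **18** is the hydrolysis product of ester **17**. The C7–C11 bond of **17** is cut in the [3,3] sense to allylic alcohol **13** and orthoester **14**. Conjugate addition of an acetate equivalent to enone **10** would be shorter, but C7 of **10** is attacked anti to the C5 substituent, which gives the C7 epimer, and correction by equilibration through a C6 ketone is not dependable. The sigmatropic route transfers the C9 β-oxygen to a C7 β-carbon suprafacially and leaves the double bond at C8=C9, where the epoxidation needs it. The precursor is simpler by two carbons and asks only for one carbinol configuration.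

**C9 carbinol and C15 oxygen.** **13** comes from enone **10** by allylic oxidation at C15 (**11**), 1,2-reduction (**12**) and silylation of the primary hydroxyl. C15 is oxidised here for two reasons: **10** has no enolisable methylene and no second allylic C–H, and an oxygen on C15 deactivates the side-chain alkene before the peracid step.

**Ring unsaturation and vinyl group.** **10** comes from ketone **8** through silyl enol ether **9**; only C8 can be enolised and only C7–C8 can be dehydrogenated. **8** comes from sulfoxide **7** by thermal elimination.

**Key disconnection.** In **7** the bonds C5–C4 and C10–C1 are cut together, which leads to the achiral enone **3**, Grignard reagent **4** and vinyl sulfoxide **5**. Both stereocentres of the difficult vicinal pair, one of them quaternary, arise across one flat double bond. Building the ring from an open chain would mean setting this pair without the help of a ring. The forward reaction must add to a β-carbon that lies between a ketal carbon and a methyl-bearing α-carbon, with one enantioface selected, and the enolate must be alkylated on carbon, trans to the new group.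

**Enone.** **3** comes from dienone **2** by saturation of its unsubstituted double bond, and **2** from phenol **1** by oxidative ketalisation, which fixes the C6 oxygen from the start.

## Roads not taken

**Alternative 1:** The cut is the C8=C9 double bond of a cyclohexene. Ring-closing metathesis of triene **A2** (a vinyl group on C7, two vinyl groups and the methyl on C10) with a chiral molybdenum imido alkylidene of the type Mo(N-2,6-i-Pr2C6H3)(CHCMe2Ph)(diolate), diolate being an enantiopure biphenyl-2,2'-diolate, would have to engage one of the two diastereotopic C10 vinyl groups to give cyclohexene **A1**.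
- Merits: the quaternary centre becomes stereogenic under neutral conditions without enolate chemistry. **A1** already holds the C6 oxygen, the C7 acetate chain and the C15 oxygen, and it has the same C8=C9 alkene as **17**, so it could use the same epoxidation–lactonisation.
- Weak points: **A2** needs three contiguous stereocentres (C5, C6, C7) built in an open chain next to a fully substituted carbon. The group selection is a matched/mismatched problem in which the catalyst must override those centres. The 1,1-disubstituted alkene on C5 can compete with the C10 vinyl groups for the C7 vinyl group (cyclopentene formation). The catalyst is sensitive to air and protic groups.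
- Comparison: **A1** is further advanced than **7**, and here this road is better; the chosen plan needs steps 4–9 to reach the comparable **17**. Against that, the chosen plan reaches the C5/C10 pair in three steps from a commercial phenol by a catalytic step on a flat, achiral substrate, and its stereochemical risk falls early rather than on a long-chain intermediate.

**Alternative 2:** The cuts are C7–C8 and the lactone C12–O bond. Zerovalent indium (In powder) would insert into the allylic C–Br bond of bromo aldehyde **A4**; the allylindium would add through its γ-carbon C7 to the C8 aldehyde, and the C8 alkoxide would close the lactone on the ester to give lactone **A3**.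
- Merits: the carbocycle, the lactone, the methylene group and the C7 and C8 stereocentres form in one step that tolerates esters and water. **A3** is only two protecting-group exchanges from **29**. This endgame is clearly shorter than the nine steps that follow the Claisen rearrangement in the chosen plan, and it needs no late enolate.
- Weak points: C5, C6, C9 and the quaternary C10 must all be set in the open chain of **A4**. The vicinal quaternary/tertiary pair is the hardest element of the target and has no ring to help. The aldehyde is neopentyl and α-alkoxy (slow addition, risk of epimerisation at C9). The two new centres form relative to four resident ones through a transition state whose preference cannot be predicted, with no later correction.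
- Comparison: the chosen plan answers the shorter endgame with an early, catalytic solution for C5/C10 and with ring-based relay of every later centre.

**Alternative 3:** The cuts are C5–C6 and C9–C10. An endo Diels–Alder reaction of diene **A6** (C6 to C9) with dienophile **A7** (C5 and C10) under a chiral Lewis acid would give cycloadduct **A5** with a C7=C8 double bond.
- Merits: the ring and three stereocentres (C5, C6, C10) form at once from two achiral components. The C6 oxygen arrives in its final configuration, which the chosen plan sets only in step 17 and by substrate control; on this point the cycloaddition is better.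
- Weak points: the dienophile is trisubstituted and carries two different acceptors, so regiochemistry and endo preference both depend on the ketone dominating the ester. A quaternary carbon must be formed with a diene of modest reactivity. C9 emerges as an unfunctionalised methylene that has to be oxidised later. The ester must become the vinyl group and the acetyl group the oxygenated isopropenyl unit, the latter through an epimerisable, hindered ketone.
- Comparison: the chosen plan starts with C9 as the carbonyl and C6 as a ketal, so every ring carbon already has a usable oxidation level, and it brings in both alkenyl groups as such.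

Key step: step 3

## Route

Remark on the chemistry: the sense of induction of the ferrocenyl diphosphine on enone **3** cannot be predicted with certainty. The enantiomer of the ligand in step 3 is chosen to give the (3S) configuration of **7**; both antipodes are commercially available. Compounds **1**, **4**, **5**, **14** and **21** are purchased.

Step 1
Reactants: 1 4-methoxy-2-methylphenol
Product: 2 4,4-dimethoxy-2-methylcyclohexa-2,5-dien-1-one
Conditions: PhI(OAc)2, MeOH, 0 °C
Reagents that add atoms: methanol, CO
Why: Oxidative dearomatisation of a para-alkoxyphenol by trivalent iodine (quinone monoketal synthesis): after ligand exchange at iodine, methanol adds at the para carbon that already bears methoxy, giving the gem-dimethoxy carbon that becomes C6.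

Step 2
Reactants: 2 4,4-dimethoxy-2-methylcyclohexa-2,5-dien-1-one
Product: 3 4,4-dimethoxy-2-methylcyclohex-2-en-1-one
Conditions: H2 (1 atm), RhCl(PPh3)3 (cat.), toluene, rt
Reagents that add atoms: none
Why: Homogeneous hydrogenation with RhCl(PPh3)3 is governed by alkene substitution, so the unsubstituted C5=C6 bond of the cross-conjugated dienone should be saturated and the methyl-bearing C2=C3 bond kept; the neutral catalyst should not cause the reductive aromatisation that a heterogeneous palladium catalyst would.

Step 3
Reactants: 3 4,4-dimethoxy-2-methylcyclohex-2-en-1-one; 4 isopropenylmagnesium bromide; 5 phenyl vinyl sulfoxide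
Product: 7 (2S,3S)-4,4-dimethoxy-2-methyl-2-[2-(phenylsulfinyl)ethyl]-3-(prop-1-en-2-yl)cyclohexan-1-one (sulfinylethyl chain α and trans to the isopropenyl group; both epimers at sulfur), via bromomagnesium enolate 6 (not isolated)
Conditions: CuBr·SMe2 (5 mol %), 1-[2-(diphenylphosphino)ferrocenyl]ethyldicyclohexylphosphine (Josiphos, 6 mol %, enantiomer giving the 3S ketone), t-BuOMe, −78 °C, slow addition of 4; then 5, THF/DMPU, −78 to 0 °C; aq. NH4Cl
Reagents that add atoms: none
Why: This is a copper-catalysed asymmetric 1,4-addition of a Grignard reagent to a cyclic enone followed by Michael trapping of the enolate; the closest known reaction types are ferrocenyl-diphosphine/CuBr·SMe2 additions to cyclohexenones with enolate capture and additions of ketone enolates to phenyl vinyl sulfoxide as a vinyl cation equivalent. The ligated alkenylcopper–magnesium species binds the C5=C10 π bond of 3, transfers the isopropenyl group to C5 through a trivalent copper intermediate and leaves the C9–C10 bromomagnesium enolate 6 regiospecifically. No ring is closed; the two new bonds are C5–C4 and C10–C1. C5 is set by the chiral ligand, which selects one enantioface of the flat enone; the ketal carbon C6 carries two identical methoxy groups and adds no bias of its own. C10 is set by the substrate: the enolate carbon attacks the β-carbon of 5 on the face opposite the adjacent, newly introduced isopropenyl group, which places the two-carbon chain trans to it and the methyl group cis. The step needs 1,4- over 1,2-addition (secured by monovalent copper, low temperature and slow addition), carbon over oxygen alkylation, and no enolate equilibration (C6 has no hydrogen and proton transfer from C8 is slow at low temperature, while DMPU raises the nucleophilicity of the magnesium enolate). The sulfinyl carbanion is protonated on quench, and the sulfur stereocentre is irrelevant because step 4 removes it.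

Step 4
Reactants: 7 (2S,3S)-4,4-dimethoxy-2-methyl-2-[2-(phenylsulfinyl)ethyl]-3-(prop-1-en-2-yl)cyclohexan-1-one
Product: 8 (2S,3S)-4,4-dimethoxy-2-methyl-3-(prop-1-en-2-yl)-2-vinylcyclohexan-1-one
Conditions: NaHCO3, toluene, 110 °C
Reagents that add atoms: none
Why: Sulfoxide pyrolysis (thermal syn elimination through a five-membered transition state): the only β-hydrogens are on C1, so the C1=C2 vinyl group should form from both sulfur epimers; the trans 1,2-dialkenyl unit should not undergo Cope ring expansion at this temperature because the ten-membered diene would be much more strained.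

Step 5
Reactants: 8 (2S,3S)-4,4-dimethoxy-2-methyl-3-(prop-1-en-2-yl)-2-vinylcyclohexan-1-one
Product: 10 (5S,6S)-4,4-dimethoxy-6-methyl-5-(prop-1-en-2-yl)-6-vinylcyclohex-2-en-1-one, via trimethylsilyl enol ether 9 (not isolated)
Conditions: LiN(SiMe3)2, Me3SiCl, THF, −78 °C; then Pd(OAc)2 (1.1 equiv), MeCN, rt
Reagents that add atoms: none
Why: Saegusa–Ito dehydrogenation: the ketone can enolise only toward C8 because C10 is quaternary, and divalent palladium converts the silyl enol ether into the C7=C8 enone by β-hydride loss from C7; the ketal carbon C6 prevents any further unsaturation.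

Step 6
Reactants: 10 (5S,6S)-4,4-dimethoxy-6-methyl-5-(prop-1-en-2-yl)-6-vinylcyclohex-2-en-1-one
Product: 11 4,4-dimethoxy-5-(3-hydroxyprop-1-en-2-yl)-6-methyl-6-vinylcyclohex-2-en-1-one (C5 side chain β; C10 methyl β and vinyl α)
Conditions: SeO2 (cat.), t-BuOOH, CH2Cl2, rt
Reagents that add atoms: tert-butyl hydroperoxide, CC(C)(C)OO (terminal oxidant; the oxygen is passed on through SeO2, O=[Se]=O)
Why: Selenium dioxide allylic oxidation (ene reaction, then [2,3]-sigmatropic shift) of the methyl group of a 1,1-disubstituted alkene; enone 10 offers no competing site, since it has no α-methylene, the vinyl group has no allylic hydrogen and the C5 methine lies between two fully substituted carbons; any aldehyde from over-oxidation is returned to the alcohol in step 7.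

Step 7
Reactants: 11 4,4-dimethoxy-5-(3-hydroxyprop-1-en-2-yl)-6-methyl-6-vinylcyclohex-2-en-1-one
Product: 12 4,4-dimethoxy-5-(3-hydroxyprop-1-en-2-yl)-6-methyl-6-vinylcyclohex-2-en-1-ol with the C9 hydroxyl β (cis to C14)
Conditions: NaBH4, CeCl3·7H2O, MeOH, −40 °C
Reagents that add atoms: none
Why: Luche 1,2-reduction: hydride should enter C9 axially on the α face, anti to the axial C10 methyl group of the half-chair that keeps the C5 side chain equatorial (the β face carries C14 and, 1,3 to the carbonyl, the C5 side chain), giving the C9 β-alcohol that step 9 requires; methanol exchange at the dimethyl ketal is degenerate.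

Step 8
Reactants: 12 C9 β-hydroxy C15-hydroxy diol
Product: 13 C15 tert-butyldimethylsilyl ether of 12 (C9 hydroxyl free)
Conditions: TBSCl, imidazole, CH2Cl2, 0 °C
Reagents that add atoms: tert-butyldimethylsilyl chloride, CC(C)(C)[Si](C)(C)Cl
Why: Silylation of the primary allylic hydroxyl in preference to the C9 hydroxyl, which is flanked by the quaternary C10; the C15 oxygen must be masked so that it cannot enter the orthoester exchange of step 9, and a silyl ether survives the bases of steps 10 and 12.

Step 9
Reactants: 13 C15 silyl ether with free C9 β-hydroxyl; 14 trimethyl orthoacetate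
Product: 17 methyl 2-[6,6-dimethoxy-4-methyl-5-[3-(tert-butyldimethylsilyloxy)prop-1-en-2-yl]-4-vinylcyclohex-2-en-1-yl]acetate (C7 acetate chain β; C8=C9 double bond), via mixed orthoester 15 (not isolated), via ketene acetal 16 (not isolated)
Conditions: MeC(OMe)3 (excess), EtCO2H (cat.), xylene, 135 °C, MeOH distilled off
Reagents that add atoms: none
Why: Johnson–Claisen rearrangement: acid-catalysed exchange gives the mixed orthoester, loss of methanol gives the ketene acetal, and the [3,3] shift across C9–C8=C7 is suprafacial, so the C7–C11 bond forms on the β face from which the C9 oxygen departs and the double bond moves to C8=C9; trimethyl orthoacetate is chosen so that any exchange at the dimethyl ketal is degenerate.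

Step 10
Reactants: 17 methyl ester with C7 chain β
Product: 18 2-[6,6-dimethoxy-4-methyl-5-[3-(tert-butyldimethylsilyloxy)prop-1-en-2-yl]-4-vinylcyclohex-2-en-1-yl]acetic acid (C7 chain β)
Conditions: LiOH, THF/MeOH/H2O, rt; then 1 M HCl to pH 4, 0 °C
Reagents that add atoms: lithium hydroxide, [Li+].[OH-]
Why: Saponification of an unhindered methyl ester; the silyl ether and the ketal are stable to hydroxide, and the acidification is brief, cold and stopped at pH 4.

Step 11
Reactants: 18 γ,δ-unsaturated acid
Product: 20 cis-fused γ-lactone with C8 oxygen β and C7–C11 β carrying a C9 α-hydroxyl (C6 dimethyl ketal; C15 silyl ether), via α-epoxy acid 19 (not isolated)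
Conditions: mCPBA (1.05 equiv), CH2Cl2, 0 °C to rt
Reagents that add atoms: meta-chloroperbenzoic acid, OOC(=O)c1cccc(Cl)c1
Why: Peracid epoxidation followed by intramolecular epoxide opening (epoxy acid lactonisation): the cis-disubstituted ring alkene is the most electron-rich of the three (the side-chain alkene is deactivated by its allylic silyloxy group and screened by C6 and C10, and the vinyl group is monosubstituted), and its β face is closed by the pseudoaxial C14 and the axial C6 methoxy group, so oxygen should be delivered to the α face; the carboxyl group tethered on the β face then attacks C8 in the 5-exo, trans-diaxial mode with inversion, catalysed by the aryl carboxylic acid formed, which gives the cis-fused lactone with the C8 oxygen β and leaves the C9 hydroxyl α.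

Step 12
Reactants: 20 hydroxy lactone; 21 N,N-dimethylmethyleneiminium iodide
Product: 22 C11-(dimethylaminomethyl) derivative of 20 (both C11 epimers)
Conditions: LiN(i-Pr)2 (2.3 equiv), THF, −78 °C; then 21, −78 °C to rt
Reagents that add atoms: none
Why: Mannich reaction of a lactone enolate: the first equivalent of base forms the C9 alkoxide and the second the C11 enolate (the only enolisable carbon while C6 is a ketal), which attacks the iminium salt; the C11 configuration is of no consequence.

Step 13
Reactants: 22 Mannich base
Product: 24 α-methylene lactone (C11=C13) with free C9 α-hydroxyl (C6 dimethyl ketal; C15 silyl ether), via quaternary ammonium iodide 23 (not isolated)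
Conditions: MeI, MeOH, rt; then NaHCO3 (aq.), CH2Cl2
Reagents that add atoms: none
Why: Quaternisation of the tertiary amine and base-induced loss of trimethylamine (Hofmann-type elimination through the lactone enolate) should give the exocyclic methylene group under conditions too mild to affect the ketal or the silyl ether.

Step 14
Reactants: 24 silylated methylene lactone
Product: 25 C9 α-hydroxy C15-hydroxy methylene lactone (C6 dimethyl ketal)
Conditions: HF·pyridine, pyridine, THF, 0 °C
Reagents that add atoms: none
Why: Fluoride-induced cleavage of the silyl ether; the pyridine-buffered, water-free medium spares the dimethyl ketal and does not add to the methylene lactone.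

Step 15
Reactants: 25 diol
Product: 26 C9 α-acetoxy C15-acetoxy methylene lactone (C6 dimethyl ketal)
Conditions: Ac2O, DMAP (cat.), pyridine, CH2Cl2, rt
Reagents that add atoms: acetic anhydride, CC(=O)OC(C)=O
Why: Nucleophile-catalysed acylation: the two hydroxyls that end as acetates (C9 and C15) are esterified together while C6 is still a ketal, which keeps the isobutyrate site apart.

Step 16
Reactants: 26 diacetate ketal
Product: 27 C6 ketone of 26
Conditions: TsOH·H2O (cat.), acetone/H2O, 0 °C to rt
Reagents that add atoms: water, O
Why: Acid-catalysed hydrolysis of the dimethyl ketal through the oxocarbenium ion; the conditions are kept mild and the ketone is used at once, because its C8 oxygen is β to the carbonyl (elimination) and C5 and C7 are enolisable.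

Step 17
Reactants: 27 C6 ketone
Product: 28 C6 β-alcohol (hydroxyl cis to the C5 and C7 substituents)
Conditions: NaBH4, CeCl3·7H2O, MeOH, −78 °C
Reagents that add atoms: none
Why: Luche reduction (the cerium salt also suppresses conjugate reduction of the methylene lactone): the β face of the C6 carbonyl is closed by the C5 and C7 substituents and, 1,3 to it, by C14 and the lactone oxygen, so hydride should add from the α face and give the β (axial) alcohol.

Step 18
Reactants: 28 C6 β-alcohol
Product: 29 CNP0500052.1
Conditions: (i-PrCO)2O, DMAP, Et3N, CH2Cl2, rt to 40 °C
Reagents that add atoms: isobutyric anhydride, CC(C)C(=O)OC(=O)C(C)C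
Why: DMAP-catalysed esterification of the hindered axial C6 hydroxyl with the anhydride; no other free hydroxyl remains and the methylene lactone tolerates the amine bases.

## Compound list

1 | 4-methoxy-2-methylphenol | COc1ccc(O)c(C)c1 | starting material
2 | 4,4-dimethoxy-2-methylcyclohexa-2,5-dien-1-one | COC1(OC)C=CC(=O)C(C)=C1 | intermediate
3 | 4,4-dimethoxy-2-methylcyclohex-2-en-1-one | COC1(OC)CCC(=O)C(C)=C1 | intermediate
4 | isopropenylmagnesium bromide | CC(=C)[Mg]Br | starting material
5 | phenyl vinyl sulfoxide | C=CS(=O)c1ccccc1 | starting material
6 | bromomagnesium C9–C10 enolate formed by isopropenyl addition to 3 (C5 isopropenyl β; not isolated) | CC1=C(O[Mg]Br)CCC(OC)(OC)[C@H]1C(C)=C | intermediate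
7 | (2S,3S)-4,4-dimethoxy-2-methyl-2-[2-(phenylsulfinyl)ethyl]-3-(prop-1-en-2-yl)cyclohexan-1-one (sulfinylethyl α, trans to isopropenyl; both epimers at sulfur) | O=S(CC[C@]1(C)C(=O)CCC(OC)(OC)[C@H]1C(C)=C)c1ccccc1 | intermediate
8 | (2S,3S)-4,4-dimethoxy-2-methyl-3-(prop-1-en-2-yl)-2-vinylcyclohexan-1-one | C=C[C@]1(C)C(=O)CCC(OC)(OC)[C@H]1C(C)=C | intermediate
9 | trimethylsilyl enol ether of 8 (C8=C9; not isolated) | C=C[C@]1(C)C(O[Si](C)(C)C)=CCC(OC)(OC)[C@H]1C(C)=C | intermediate
10 | (5S,6S)-4,4-dimethoxy-6-methyl-5-(prop-1-en-2-yl)-6-vinylcyclohex-2-en-1-one | C=C[C@]1(C)C(=O)C=CC(OC)(OC)[C@H]1C(C)=C | intermediate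
11 | 4,4-dimethoxy-5-(3-hydroxyprop-1-en-2-yl)-6-methyl-6-vinylcyclohex-2-en-1-one (C5 side chain β; C10 methyl β, vinyl α) | C=C[C@]1(C)C(=O)C=CC(OC)(OC)[C@H]1C(=C)CO | intermediate
12 | 4,4-dimethoxy-5-(3-hydroxyprop-1-en-2-yl)-6-methyl-6-vinylcyclohex-2-en-1-ol, C9 hydroxyl β (cis to C14) | C=C[C@]1(C)[C@@H](O)C=CC(OC)(OC)[C@H]1C(=C)CO | intermediate
13 | C15 tert-butyldimethylsilyl ether of 12 (C9 β-hydroxyl free) | C=C[C@]1(C)[C@@H](O)C=CC(OC)(OC)[C@H]1C(=C)CO[Si](C)(C)C(C)(C)C | intermediate
14 | trimethyl orthoacetate | CC(OC)(OC)OC | starting material
15 | mixed orthoester of 13 at the C9 oxygen (not isolated) | C=C[C@]1(C)[C@@H](OC(C)(OC)OC)C=CC(OC)(OC)[C@H]1C(=C)CO[Si](C)(C)C(C)(C)C | intermediate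
16 | ketene acetal of 13, C9–O–C(OMe)=CH2 (not isolated) | C=C[C@]1(C)[C@@H](OC(=C)OC)C=CC(OC)(OC)[C@H]1C(=C)CO[Si](C)(C)C(C)(C)C | intermediate
17 | methyl 2-[6,6-dimethoxy-4-methyl-5-[3-(tert-butyldimethylsilyloxy)prop-1-en-2-yl]-4-vinylcyclohex-2-en-1-yl]acetate (C7 chain β, cis to the C5 side chain and C14) | C=C[C@]1(C)C=C[C@@H](CC(=O)OC)C(OC)(OC)[C@H]1C(=C)CO[Si](C)(C)C(C)(C)C | intermediate
18 | carboxylic acid corresponding to 17 | C=C[C@]1(C)C=C[C@@H](CC(=O)O)C(OC)(OC)[C@H]1C(=C)CO[Si](C)(C)C(C)(C)C | intermediate
19 | 8α,9α-epoxide of 18 (not isolated) | C=C[C@]1(C)[C@@H]2O[C@@H]2[C@@H](CC(=O)O)C(OC)(OC)[C@H]1C(=C)CO[Si](C)(C)C(C)(C)C | intermediate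
20 | cis-fused γ-lactone (C8–O β, C7–C11 β) with C9 α-hydroxyl, C6 dimethyl ketal and C15 silyl ether | C=C[C@]1(C)[C@H](O)[C@H]2OC(=O)C[C@H]2C(OC)(OC)[C@H]1C(=C)CO[Si](C)(C)C(C)(C)C | intermediate
21 | N,N-dimethylmethyleneiminium iodide | C[N+](C)=C.[I-] | starting material
22 | C11-(dimethylaminomethyl) derivative of 20 (both C11 epimers) | C=C[C@]1(C)[C@H](O)[C@H]2OC(=O)C(CN(C)C)[C@H]2C(OC)(OC)[C@H]1C(=C)CO[Si](C)(C)C(C)(C)C | intermediate
23 | trimethylammonium iodide of 22 (not isolated) | C=C[C@]1(C)[C@H](O)[C@H]2OC(=O)C(C[N+](C)(C)C)[C@H]2C(OC)(OC)[C@H]1C(=C)CO[Si](C)(C)C(C)(C)C.[I-] | intermediate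
24 | α-methylene lactone with C9 α-hydroxyl, C6 dimethyl ketal and C15 silyl ether | C=C[C@]1(C)[C@H](O)[C@H]2OC(=O)C(=C)[C@H]2C(OC)(OC)[C@H]1C(=C)CO[Si](C)(C)C(C)(C)C | intermediate
25 | α-methylene lactone with C9 α-hydroxyl and C15 hydroxyl (C6 dimethyl ketal) | C=C[C@]1(C)[C@H](O)[C@H]2OC(=O)C(=C)[C@H]2C(OC)(OC)[C@H]1C(=C)CO | intermediate
26 | C9,C15-diacetate of 25 (C6 dimethyl ketal) | C=C[C@]1(C)[C@H](OC(C)=O)[C@H]2OC(=O)C(=C)[C@H]2C(OC)(OC)[C@H]1C(=C)COC(C)=O | intermediate
27 | C6 ketone of 26 | C=C[C@]1(C)[C@H](OC(C)=O)[C@H]2OC(=O)C(=C)[C@H]2C(=O)[C@H]1C(=C)COC(C)=O | intermediate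
28 | C6 β-alcohol (hydroxyl cis to the C5 and C7 substituents) | C=C[C@]1(C)[C@H](OC(C)=O)[C@H]2OC(=O)C(=C)[C@H]2[C@@H](O)[C@H]1C(=C)COC(C)=O | intermediate
29 | CNP0500052.1 | C=C[C@]1(C)[C@H](OC(C)=O)[C@H]2OC(=O)C(=C)[C@H]2[C@@H](OC(=O)C(C)C)[C@H]1C(=C)COC(C)=O | target

## Step count and uncertain steps

Total: 18 steps. Longest linear sequence: 18 steps (1 to 29); 4, 5, 14 and 21 enter as purchased reagents.

**Step 3 (key step).** Addition of 4 to C5 may be slow because C5 lies between the ketal carbon and the methyl-bearing C10. The ligand-free background reaction (loss of enantioselectivity) and 1,2-addition then gain ground, and the bromomagnesium enolate may be protonated or may exchange its proton before it adds to 5. Fallback: starting from 3, the conjugate addition is run with Me3SiCl present and the trimethylsilyl enol ether F1 is isolated. MeLi in THF releases the lithium enolate F2, the counter-ion for which additions to 5 are best established, and F2 is treated with 5 to return to the route at 7. The two bond formations are thus uncoupled, and each can be optimised and checked separately.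

**Step 7.** Facial selectivity of hydride addition may be poor, because the two half-chairs of 11 expose different faces; the wrong carbinol configuration would be carried into C7. Fallback: starting from 11, the primary hydroxyl is silylated first to give the keto silyl ether F3. The ketone is then reduced under catalyst control with BH3·SMe2 and the B-methyl oxazaborolidine derived from diphenylprolinol (the antipode matched to the substrate), returning to the route at 13.

**Step 9.** Orthoester exchange at the neopentyl-type C9 hydroxyl may be slow, and the carboxylic acid catalyst may ionise the allylic alcohol or eliminate methanol from the ketal before the rearrangement. The transition state also brings the forming C7–C11 bond into a 1,3-relationship with the C5 side chain. Fallback: starting from 13, acetylation gives the allylic acetate F4. LiN(i-Pr)2 and Me3SiCl at −78 °C give the silyl ketene acetal F5, which rearranges on warming (Ireland–Claisen rearrangement) and after aqueous work-up returns to the route at acid 18.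

**Step 11.** The peracid may lose chemoselectivity (epoxidation of the side-chain alkene) or attack the β face. Fallback: starting from 18, iodolactonisation (I2, NaHCO3) is intramolecular and therefore specific for C8=C9; it gives the iodolactone F6 (C8 oxygen β, C9 iodide α). K2CO3 in MeOH opens the lactone and closes the β-epoxy methyl ester F7. Buffered acetolysis (AcOH, NaOAc) opens F7 in the trans-diaxial sense at C9 from the α face, and the freed C8 hydroxyl lactonises to the acetoxy lactone F8. K2CO3 in MeOH removes the acetate and returns to the route at 20.

**Step 17 (with step 16).** The ketone 27 may lose the lactone carboxylate by β-elimination or epimerise next to the carbonyl during hydrolysis, and hydride may attack the β face if the ring adopts another conformation. Fallback for the facial problem: starting from 27, if the C6 α-alcohol F9 is formed, Mitsunobu esterification with isobutyric acid (PPh3, diisopropyl azodicarboxylate) inverts C6 and returns to the route directly at 29.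

## Further compounds

F1 | step 3 | trimethylsilyl enol ether of 4,4-dimethoxy-2-methyl-3-(prop-1-en-2-yl)cyclohexan-1-one (C9–C10 enol ether) | CC1=C(O[Si](C)(C)C)CCC(OC)(OC)[C@H]1C(C)=C
F2 | step 3 | lithium enolate corresponding to F1 | CC1=C(O[Li])CCC(OC)(OC)[C@H]1C(C)=C
F3 | step 7 | C15 tert-butyldimethylsilyl ether of 11 | C=C[C@]1(C)C(=O)C=CC(OC)(OC)[C@H]1C(=C)CO[Si](C)(C)C(C)(C)C
F4 | step 9 | C9 β-acetate of 13 | C=C[C@]1(C)[C@@H](OC(C)=O)C=CC(OC)(OC)[C@H]1C(=C)CO[Si](C)(C)C(C)(C)C
F5 | step 9 | trimethylsilyl ketene acetal of F4 | C=C[C@]1(C)[C@@H](OC(=C)O[Si](C)(C)C)C=CC(OC)(OC)[C@H]1C(=C)CO[Si](C)(C)C(C)(C)C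
F6 | step 11 | iodolactone of 18 (C8 oxygen β, C9 iodide α) | C=C[C@]1(C)[C@H](I)[C@H]2OC(=O)C[C@H]2C(OC)(OC)[C@H]1C(=C)CO[Si](C)(C)C(C)(C)C
F7 | step 11 | 8β,9β-epoxide of methyl ester 17 | C=C[C@]1(C)[C@H]2O[C@H]2[C@@H](CC(=O)OC)C(OC)(OC)[C@H]1C(=C)CO[Si](C)(C)C(C)(C)C
F8 | step 11 | C9 α-acetate of 20 | C=C[C@]1(C)[C@H](OC(C)=O)[C@H]2OC(=O)C[C@H]2C(OC)(OC)[C@H]1C(=C)CO[Si](C)(C)C(C)(C)C
F9 | step 17 | C6 α-alcohol (C6 epimer of 28) | C=C[C@]1(C)[C@H](OC(C)=O)[C@H]2OC(=O)C(=C)[C@H]2[C@H](O)[C@H]1C(=C)COC(C)=O
A1 | alternative 1 | tert-butyl 2-[6-(tert-butyldimethylsilyloxy)-4-methyl-5-[3-(triisopropylsilyloxy)prop-1-en-2-yl]-4-vinylcyclohex-2-en-1-yl]acetate | C=C[C@]1(C)C=C[C@@H](CC(=O)OC(C)(C)C)[C@@H](O[Si](C)(C)C(C)(C)C)[C@H]1C(=C)CO[Si](C(C)C)(C(C)C)C(C)C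
A2 | alternative 1 | open-chain triene with C7 vinyl group and two vinyl groups on C10 | C=CC(C)(C=C)[C@H](C(=C)CO[Si](C(C)C)(C(C)C)C(C)C)[C@H](O[Si](C)(C)C(C)(C)C)[C@@H](C=C)CC(=O)OC(C)(C)C
A3 | alternative 2 | cis-fused α-methylene lactone with C9 para-methoxybenzyl ether, C6 tert-butyldimethylsilyl ether and C15 acetate | C=C[C@]1(C)[C@H](OCc3ccc(OC)cc3)[C@H]2OC(=O)C(=C)[C@H]2[C@@H](O[Si](C)(C)C(C)(C)C)[C@H]1C(=C)COC(C)=O
A4 | alternative 2 | open-chain C8 aldehyde with Z-configured methyl 2-(bromomethyl)enoate terminus | O=C[C@@H](OCc1ccc(OC)cc1)[C@@](C)(C=C)[C@H](C(=C)COC(C)=O)[C@H](O[Si](C)(C)C(C)(C)C)/C=C(\CBr)C(=O)OC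
A5 | alternative 3 | methyl 6-acetyl-5-(tert-butyldimethylsilyloxy)-1-methylcyclohex-3-ene-1-carboxylate (acetyl and silyloxy cis, ester trans to acetyl) | COC(=O)[C@]1(C)CC=C[C@@H](O[Si](C)(C)C(C)(C)C)[C@H]1C(C)=O
A6 | alternative 3 | (E)-1-(tert-butyldimethylsilyloxy)buta-1,3-diene | C=C/C=C/O[Si](C)(C)C(C)(C)C
A7 | alternative 3 | methyl (E)-2-methyl-4-oxopent-2-enoate | COC(=O)/C(C)=C/C(C)=O
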